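(The numbers in the tables were generated by integration on assumed constants.)

In a one-step world with c(reagent) held, the amount of substrate cancels out of a percentage of the charge, and each equal stretch of time removes the same fraction of what isomer of the product has still to gain.

| flask | substrate | reagent | free catalyst | remark | time |
|---|---|---|---|---|---|
| Thursday's | 10 mM | 20 mM | 2 mM | run made earlier |  |
| Tuesday's | 15 mM | 20 mM | 2 mM | run made earlier |  |
| Friday's | 20 mM | 20 mM | 4 mM | run made earlier |  |
| flask | 20 mM | 20.0 mM | 2.0 mM |  | 15 d |

- Thursday's (time / d: isomer of the product / %, target / %): 0.500: 10.3, 16.1; 0.833: 13.1, 9.4; 1.67: 13.9, 3.5; 3.00: 14.0, 3.2; 5.00: 9.0, 0.3; 10.0: 5.8, 0; 20.0: 1.0, 1.8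
- Tuesday's (time / d: isomer of the product / %, target / %): 0.500: 7.9, 13.2; 0.833: 13.3, 9.0; 1.67: 14.0, 6.8; 3.00: 13.0, 3.3; 5.00: 10.3, 1.6; 10.0: 6.7, 1.4; 20.0: 1.6, 0.7
- Friday's (time / d: isomer of the product / %, target / %): 0.500: 10.7, 11.1; 1.25: 13.7, 6.1; 3.00: 12.7, 3.0; 8.00: 6.2, 0; 20.0: 1.1, 1.6

(readings scatter by 1 percentage point)

* time, not beyond 15 d, at which the flask holds most isomer of the product
* the amount of isomer of the product, in percent of the substrate charged, at that time
* the first time at which isomer of the product reaches 3.9 %, in the same percent

- what was read earlier has a scatter of 1 percentage point, one standard deviation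

Two chemists read these runs, and they share a top. The isomer readings at 1.67 d, 1.67 d and 1.25 d average 13.9 %; call this mean the ceiling, the peak share of isomer counted on the smaller charge, the limiting reagent.

They part on the climb. She orders it by c(substrate)/c(free catalyst): Tuesday's, at 7.50, reads 7.9 % at 0.500 d, while Thursday's, at 5.00, reads 10.3 %. The flask stands at 10.0, so she expects a slower rise.

I order it by c(reagent), which is 20.0 mM in the flask as in the runs. Her gap is 2.4 percentage points against a scatter of 1 point on each reading, and by 0.833 d Tuesday's stands at 13.3 %, Thursday's at 13.1 %.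

So I pool the readings at 0.500 d and work with the fraction left. Their mean, 9.63 %, leaves 30.7 % of the ceiling to gain, which makes the climb 2.37 /d. The flask reaches 3.9 % with 71.9 % left, at 0.139 d.

Her view keeps the top: at ratios from 5.00 to 7.50 those three readings span 0.3 points, against a scatter of 1 point.

The forecast, her number, gives 2.1 d (1.3 d to 3.3 d), 13.9 % (12.6 % to 15.2 %) and 0.28 d (0.15 d to 0.45 d), since “it should rise somewhat slower”.

    substrate + reagent ⇌ target (K = 26.0 /M, k = 5.00 /M/h)
    substrate + reagent ⇌ isomer of the product (K = 110 /M, k = 0.870 /M/h)
    target + free catalyst ⇌ isomer of the product + free catalyst, rate k3*[free catalyst]*[target] forward; the back reaction follows from the equilibrium constant (k = 6.70 /M/h)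
    free catalyst → spent catalyst (k = 0.0210 /h)
    substrate + reagent → uncatalysed product (k = 3.80 /M/h)

The flask peaks at 1.83 d with 12.9 %, 1.00 point under the ceiling, and reaches 3.9 % at 0.134 d, against my 0.139 d. In the neighbouring flask with 5.0 mM of reagent, reagent is the smaller charge, a quarter of the substrate. The ceiling on that charge gives 3.47 % of the substrate charged, and that flask peaks at 3.95 %. At 15.0 d it holds 75.1 % of its substrate, with 0.31 % of its reagent left.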